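## Retrosynthetic overview

- The target is 5-hydroxy-7,8-dimethoxy-2-(2,6-dimethoxyphenyl)chromen-4-one. The plan rests on ring A: its oxygens on C5, C7 and C8a sit 1,3,5 around the acyl-bearing C4a (an acylphloroglucinol, the Claisen fold of a linear tetraketide), and the fourth oxygen, on C8, is para to the 5-hydroxyl.
- Late stage: the 8-methoxy group is traced back to C8–H (Elbs oxidation para to the chelated 5-hydroxyl, then O-methylation) and the 7-methoxy group to 7-OH, which leaves the 5,7-dihydroxyflavone.
- Key disconnection: O1–C2 (ring C) and C4a–C5 (ring A) are both opened to an acyclic ynone-capped 3,5,7-triketo ester. In the forward direction ring C closes first and ring A second, in one flask; ring B is bought.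
- The chain is cut at C4–C4a into the trianion of methyl 3,5-dioxohexanoate and an alkynyl Weinreb amide, which comes in two steps from 2,6-dimethoxybenzaldehyde.

Key step: step 4

Remark: the open-chain polyketone and its pyranone isomer are drawn as keto forms although they will exist largely as enols. From the open-chain precursor onward, atoms are named by flavone numbering (O1, C2, C3, C4, C4a, C5–C8, C8a).

## Route

Step 1
Reactants: 1 2,6-dimethoxybenzaldehyde
Product: 2 2-ethynyl-1,3-dimethoxybenzene
Conditions: dimethyl (1-diazo-2-oxopropyl)phosphonate (1.3 equiv), K2CO3 (2 equiv), MeOH, 0 → 23 °C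
Reagents that add atoms: dimethyl (1-diazo-2-oxopropyl)phosphonate, CC(=O)C(=[N+]=[N-])P(=O)(OC)OC
Why: Seyferth–Gilbert homologation in its Ohira–Bestmann form, in which methanolysis frees the diazomethylphosphonate anion, this adds to the non-enolisable aldehyde, and the alkylidene carbene left after loss of phosphate and N2 rearranges by 1,2-shift to the terminal alkyne without touching the methyl ethers.

Step 2
Reactants: 2 2-ethynyl-1,3-dimethoxybenzene
Product: 4 3-(2,6-dimethoxyphenyl)-N-methoxy-N-methylprop-2-ynamide, via lithium acetylide 3 (not isolated)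
Conditions: n-BuLi (1.05 equiv), THF, −78 °C; then ClC(O)N(OMe)Me (1.2 equiv), −78 → 0 °C
Reagents that add atoms: N-methoxy-N-methylcarbamoyl chloride, CON(C)C(=O)Cl
Why: Deprotonation of the terminal alkyne followed by nucleophilic acyl substitution of the acetylide on the carbamoyl chloride should give the alkynyl Weinreb amide in one flask, since at −78 °C the chloride is a far better electrophile than the amide being formed.

Step 3
Reactants: 5 methyl 3,5-dioxohexanoate; 4 3-(2,6-dimethoxyphenyl)-N-methoxy-N-methylprop-2-ynamide
Product: 8 methyl 9-(2,6-dimethoxyphenyl)-3,5,7-trioxonon-8-ynoate, via trilithium trianion 6 (not isolated), via lithium hemiaminal adduct 7 (not isolated)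
Conditions: 5 (1.5 equiv), LiN(i-Pr)2 (4.5 equiv), THF, 0 °C; then 4 (1 equiv), −78 → −30 °C; inverse quench into cold 1 M HCl; rapid filtration through silica, used at once
Reagents that add atoms: none
Why: Weinreb ketone synthesis with a polycarbonyl polyanion, in which the last-formed and most basic terminal carbanion of 6 adds 1,2 to the amide carbonyl (the alkyne terminus is shielded by the two ortho-methoxy groups) and the chelated adduct 7 keeps the ynone masked until the acidic quench, so that neither amine nor enolate can add to it in the flask.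

Step 4
Reactants: 8 methyl 9-(2,6-dimethoxyphenyl)-3,5,7-trioxonon-8-ynoate
Product: 10 2-(2,6-dimethoxyphenyl)-5,7-dihydroxy-4H-chromen-4-one, via pyranone keto ester 9 (not isolated)
Conditions: Mg(OMe)2 (5 equiv), MeOH, 23 → 60 °C, N2; then 1 M HCl
Reagents that add atoms: none
Why: Proposed new method: the magnesium-chelated enolate oxygen on C8a should add to the ynone carbon C2 (oxa-Michael addition, ring C, 6-endo-dig) to give pyranone 9, after which loss of a proton from the C8 methylene gives a dienolate that runs through the pyranone, is nucleophilic at C4a and attacks the ester carbon C5 (Claisen condensation, ring A, 6-exo-trig), with loss of methoxide and enolisation to the phloroglucinol ring. The closest known reaction types are the Mg(OMe)2-mediated Claisen cyclisation of 3,5,7-trioxoalkanoates to acylphloroglucinols and the base-induced closure of 1,3-diketo ynones to 4-pyranones; running both on one chain, with the Claisen donor embedded in a pyranone, has not been demonstrated. No stereocentre is formed. The step needs the Claisen fold (C4a onto C5) to win over the aldol fold (C6 onto C4) and over lactonisation of the C8a enol oxygen onto the ester: magnesium chelation favours the Claisen mode in open triketo esters, and once ring C is closed the C8a oxygen is no longer available and an aldol closure would have to build a bridged bicycle. Attack at C2 and not at C3 of the ynone follows from the polarisation of the ynone, and methoxide addition to C2 would only give a β-methoxy enone that closes to the same pyranone by addition–elimination.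

Step 5
Reactants: 10 2-(2,6-dimethoxyphenyl)-5,7-dihydroxy-4H-chromen-4-one
Product: 11 2-(2,6-dimethoxyphenyl)-5-hydroxy-7-methoxy-4H-chromen-4-one
Conditions: Me2SO4 (1.05 equiv), K2CO3 (1.5 equiv), acetone, reflux
Reagents that add atoms: dimethyl sulfate, COS(=O)(=O)OC
Why: Williamson ether synthesis with one equivalent of electrophile, in which the 7-hydroxyl (a vinylogous acid para to the C4 carbonyl) is ionised and alkylated while the 5-hydroxyl is held in a hydrogen bond to the C4 carbonyl and stays free.

Step 6
Reactants: 11 2-(2,6-dimethoxyphenyl)-5-hydroxy-7-methoxy-4H-chromen-4-one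
Product: 13 2-(2,6-dimethoxyphenyl)-5,8-dihydroxy-7-methoxy-4H-chromen-4-one, via potassium aryl sulfate 12 (not isolated)
Conditions: K2S2O8 (1.2 equiv), KOH (aq.), pyridine, 0 → 23 °C; then 2 M HCl, 90 °C, N2
Reagents that add atoms: potassium peroxodisulfate, [K+].[K+].[O-]S(=O)(=O)OOS(=O)(=O)[O-]
Why: Elbs persulfate oxidation, in which the phenoxide of the 5-hydroxyl attacks the peroxide oxygen through its para carbon C8 (C6 is ortho and not favoured), the aryl sulfate 12 is cleaved at S–O by hot acid, and the three methyl ethers are inert to the oxidant.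

Step 7
Reactants: 13 2-(2,6-dimethoxyphenyl)-5,8-dihydroxy-7-methoxy-4H-chromen-4-one
Product: 14 altisin, 2-(2,6-dimethoxyphenyl)-5-hydroxy-7,8-dimethoxy-4H-chromen-4-one
Conditions: Me2SO4 (1.05 equiv), K2CO3 (1.2 equiv), acetone, reflux, N2
Reagents that add atoms: dimethyl sulfate, COS(=O)(=O)OC
Why: Williamson ether synthesis, in which the new 8-hydroxyl is free and is alkylated, the 5-hydroxyl is again protected by its hydrogen bond to the carbonyl, and exclusion of air keeps the 5,8-quinol from oxidising to the quinone under base.

## Compound list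

1 | 2,6-dimethoxybenzaldehyde | COc1cccc(OC)c1C=O | starting material
2 | 2-ethynyl-1,3-dimethoxybenzene | C#Cc1c(OC)cccc1OC | intermediate
3 | [(2,6-dimethoxyphenyl)ethynyl]lithium, not isolated | [Li]C#Cc1c(OC)cccc1OC | intermediate
4 | 3-(2,6-dimethoxyphenyl)-N-methoxy-N-methylprop-2-ynamide | CON(C)C(=O)C#Cc1c(OC)cccc1OC | intermediate
5 | methyl 3,5-dioxohexanoate | COC(=O)CC(=O)CC(C)=O | starting material
6 | trilithium trianion of methyl 3,5-dioxohexanoate, not isolated | [Li+].[Li+].[Li+].C=C([O-])C=C([O-])C=C([O-])OC | intermediate
7 | trilithium salt of the tetrahedral adduct of 6 with 4 (hemiaminal alkoxide, chain dienolate), not isolated | [Li+].[Li+].[Li+].COC([O-])=CC([O-])=CC(=O)CC([O-])(N(C)OC)C#Cc1c(OC)cccc1OC | intermediate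
8 | methyl 9-(2,6-dimethoxyphenyl)-3,5,7-trioxonon-8-ynoate | COC(=O)CC(=O)CC(=O)CC(=O)C#Cc1c(OC)cccc1OC | intermediate
9 | methyl 4-[6-(2,6-dimethoxyphenyl)-4-oxo-4H-pyran-2-yl]-3-oxobutanoate, not isolated | COC(=O)CC(=O)Cc1cc(=O)cc(-c2c(OC)cccc2OC)o1 | intermediate
10 | 2-(2,6-dimethoxyphenyl)-5,7-dihydroxy-4H-chromen-4-one | COc1cccc(OC)c1-c1cc(=O)c2c(O)cc(O)cc2o1 | intermediate
11 | 2-(2,6-dimethoxyphenyl)-5-hydroxy-7-methoxy-4H-chromen-4-one | COc1cccc(OC)c1-c1cc(=O)c2c(O)cc(OC)cc2o1 | intermediate
12 | potassium 2-(2,6-dimethoxyphenyl)-5-hydroxy-7-methoxy-4-oxo-4H-chromen-8-yl sulfate, not isolated | [K+].COc1cccc(OC)c1-c1cc(=O)c2c(O)cc(OC)c(OS(=O)(=O)[O-])c2o1 | intermediate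
13 | 2-(2,6-dimethoxyphenyl)-5,8-dihydroxy-7-methoxy-4H-chromen-4-one | COc1cccc(OC)c1-c1cc(=O)c2c(O)cc(OC)c(O)c2o1 | intermediate
14 | altisin, 2-(2,6-dimethoxyphenyl)-5-hydroxy-7,8-dimethoxy-4H-chromen-4-one | COc1cccc(OC)c1-c1cc(=O)c2c(O)cc(OC)c(OC)c2o1 | target

## Step count

Total steps: 7. Longest linear sequence: 7 steps (1 → 2 → 4 → 8 → 10 → 11 → 13 → 14); compound 5 is bought.

## Steps most likely to fail

**Step 4 (Proposed new method).** The chain may fold the wrong way or stall. Possible processes are aldol closure before ring C has formed, arrest at the pyranone stage because the β-keto ester methylene is deprotonated in place of the C8 methylene (which deactivates the ester), and retro-Claisen cleavage of the polyketone chain by methoxide.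

Fallback (known chemistry): it sets out from 4 and comes back to the route at 10, building ring A from a preformed phloroglucinol instead of folding it. Phloroglucinol would be converted with MOMCl and i-Pr2NEt into 1,3,5-tris(methoxymethoxy)benzene F1. n-BuLi in THF at 0 °C should lithiate F1 between two of its acetal oxygens to give 2,4,6-tris(methoxymethoxy)phenyllithium F2. Addition of F2 to Weinreb amide 4 should give 3-(2,6-dimethoxyphenyl)-1-[2,4,6-tris(methoxymethoxy)phenyl]prop-2-yn-1-one F3. HCl in methanol removes the three acetal groups to give 3-(2,6-dimethoxyphenyl)-1-(2,4,6-trihydroxyphenyl)prop-2-yn-1-one F4. K2CO3 in acetone then closes ring C by 6-endo-dig oxa-Michael addition of an ortho-hydroxyl to give 10; any closure already during the deprotection leads to the same flavone.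

**Step 3.** The acylation may be diverted by conjugate addition of the trianion or of amide base to the alkynyl amide, by proton transfer that quenches the trianion, or by premature ring closure of the product during work-up and purification.

Fallback: it sets out from acetylide 3 and comes back at 8, replacing the acylation by an aldol addition and an oxidation. Quenching 3 with DMF should give 3-(2,6-dimethoxyphenyl)prop-2-ynal F5. Aldol addition of trianion 6 to F5 at −78 °C should give racemic methyl 9-(2,6-dimethoxyphenyl)-7-hydroxy-3,5-dioxonon-8-ynoate F6; the aldehyde is a hard electrophile that reacts 1,2 and needs no leaving group. MnO2 in CH2Cl2 then oxidises the propargylic alcohol of F6 to the ynone 8, which also removes the stereocentre.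

**Step 6.** The Elbs oxidation may suffer from low conversion of the chelated phenoxide, from over-oxidation of the quinol to quinone and polymeric material, and from alkaline opening of the pyranone ring.

Fallback: it sets out from 11 and comes back at the target 14, replacing steps 6 and 7 by halogenation and ether exchange.
- Exhaustive methylation of 11 (MeI, K2CO3, DMF, 60 °C) should give 2-(2,6-dimethoxyphenyl)-5,7-dimethoxy-4H-chromen-4-one F7.
- Iodination with I2 and CF3CO2Ag in CH2Cl2 is expected at C8, which is ortho to O1 and the 7-methoxy group and para to the 5-methoxy group, giving 2-(2,6-dimethoxyphenyl)-8-iodo-5,7-dimethoxy-4H-chromen-4-one F8. Ring A with three oxygen donors should react before ring B, but competition from C3′ would have to be checked.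
- Ullmann-type methoxylation (NaOMe, CuBr, MeOH–DMF, 110 °C) should give 2-(2,6-dimethoxyphenyl)-5,7,8-trimethoxy-4H-chromen-4-one F9.
- BCl3 in CH2Cl2 at −78 → 0 °C cleaves only the 5-methoxy group, which chelates boron together with the C4 carbonyl, to give 14.

Further compounds
F1 | step 4 | 1,3,5-tris(methoxymethoxy)benzene | COCOc1cc(OCOC)cc(OCOC)c1
F2 | step 4 | 2,4,6-tris(methoxymethoxy)phenyllithium | [Li]c1c(OCOC)cc(OCOC)cc1OCOC
F3 | step 4 | 3-(2,6-dimethoxyphenyl)-1-[2,4,6-tris(methoxymethoxy)phenyl]prop-2-yn-1-one | COCOc1cc(OCOC)c(C(=O)C#Cc2c(OC)cccc2OC)c(OCOC)c1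
F4 | step 4 | 3-(2,6-dimethoxyphenyl)-1-(2,4,6-trihydroxyphenyl)prop-2-yn-1-one | COc1cccc(OC)c1C#CC(=O)c1c(O)cc(O)cc1O
F5 | step 3 | 3-(2,6-dimethoxyphenyl)prop-2-ynal | O=CC#Cc1c(OC)cccc1OC
F6 | step 3 | methyl 9-(2,6-dimethoxyphenyl)-7-hydroxy-3,5-dioxonon-8-ynoate (racemic) | COC(=O)CC(=O)CC(=O)CC(O)C#Cc1c(OC)cccc1OC
F7 | step 6 | 2-(2,6-dimethoxyphenyl)-5,7-dimethoxy-4H-chromen-4-one | COc1cccc(OC)c1-c1cc(=O)c2c(OC)cc(OC)cc2o1
F8 | step 6 | 2-(2,6-dimethoxyphenyl)-8-iodo-5,7-dimethoxy-4H-chromen-4-one | COc1cccc(OC)c1-c1cc(=O)c2c(OC)cc(OC)c(I)c2o1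
F9 | step 6 | 2-(2,6-dimethoxyphenyl)-5,7,8-trimethoxy-4H-chromen-4-one | COc1cccc(OC)c1-c1cc(=O)c2c(OC)cc(OC)c(OC)c2o1
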